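**Retrosynthetic overview**
1. The C5 formyl group is installed last, by phenoxide-directed ortho-formylation of (R)-δ-tocotrienol after removal of a MOM ether.
2. The dihydropyran ring is the only ring made (the benzene ring is bought as 4-iodo-3-methylphenol). One palladium/norbornene [4+2] annulation of the aryl iodide with an (R)-γ-bromo tertiary alcohol forges C4–C4a (ortho C–H alkylation) and O1–C8a (ipso C–O coupling); the C2–O1 bond is carried in intact.
3. Enabling feature: on the benzene ring, C8a lies between C8 (methyl) and C4a. An iodide at C8a therefore has one blocked and one free ortho position, which lets norbornene relay palladium to C4a once and then leave. O1 and C4 are 1,4-related across C2, a carbon without hydrogen, so the palladium alkoxide can only reductively eliminate.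
4. The C2 stereocentre and the whole side chain come from all-E geranylgeraniol by Sharpless epoxidation, C2-selective hydride opening and primary bromination.
5. Ring order: benzene ring purchased, then dihydropyran ring (step 5).

Key step: step 5

Assumption: the target is read as (2R)-5-formyl-δ-tocotrienol (CIP order at C2: O1 > C3 > C1' > CH3); all-E geranylgeraniol and 4-iodo-3-methylphenol are taken as purchasable.

**Step 1**
Reactants: 1 all-E geranylgeraniol
Product: 2 (2R,3R)-2,3-epoxygeranylgeraniol
Conditions: Ti(OiPr)4 (cat.), D-(−)-diethyl tartrate (cat.), t-BuOOH, 4 Å MS, CH2Cl2, −20 °C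
Reagents that add atoms: tert-butyl hydroperoxide, CC(C)(C)OO
Why: Sharpless asymmetric epoxidation acts only on the allylic-alcohol alkene, and with the D-(−)-tartrate ligand oxygen should be delivered to the face that gives the (2R,3R)-epoxide (the mirror image of the outcome known for geraniol with the L-(+)-ligand), so the future C2 of the chroman is set as R by reagent control.

**Step 2**
Reactants: 2 (2R,3R)-2,3-epoxygeranylgeraniol
Product: 3 (R)-1,3-diol
Conditions: NaAlH2(OCH2CH2OMe)2, THF, 0 °C; aq. potassium sodium tartrate work-up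
Reagents that add atoms: none
Why: In this directed reductive opening of a 2,3-epoxy alcohol, hydride is delivered from the C1 alkoxyaluminate to C2, so the 1,3-diol should form while the C3–O bond of the tertiary centre is untouched (configuration retained; the C2 epoxide stereocentre is erased).

**Step 3**
Reactants: 3 (R)-1,3-diol
Product: 4 (R)-γ-bromo tertiary alcohol
Conditions: CBr4, PPh3, CH2Cl2, 0 °C
Reagents that add atoms: carbon tetrabromide, BrC(Br)(Br)Br
Why: In the Appel reaction only the primary alkoxyphosphonium ion can be displaced by bromide in an SN2 step at 0 °C, so the tertiary hydroxyl and its stereocentre should remain.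

**Step 4**
Reactants: 5 4-iodo-3-methylphenol
Product: 6 1-iodo-4-(methoxymethoxy)-2-methylbenzene
Conditions: MOMCl, iPr2NEt, CH2Cl2, 0 °C to rt
Reagents that add atoms: chloromethyl methyl ether, COCCl
Why: Williamson-type O-alkylation masks the phenol as a base-stable acetal, so that no phenoxide competes for the alkyl bromide or slows oxidative addition in step 5.

**Step 5**
Reactants: 4 (R)-γ-bromo tertiary alcohol; 6 1-iodo-4-(methoxymethoxy)-2-methylbenzene
Product: 8 (R)-δ-tocotrienol methoxymethyl ether, via aryl alkoxo palladacycle 7 (not isolated)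
Conditions: Pd(OAc)2 (10 mol%), XPhos (20 mol%), norbornene (1 equiv), Cs2CO3 (3 equiv), toluene, 100 °C, Ar
Reagents that add atoms: none
Why: Proposed new method: zerovalent palladium inserts into the C8a–I bond of 6, norbornene carbopalladation and C4a–H palladation give the aryl–norbornyl palladacycle, and this divalent palladacycle adds the primary C–Br bond of 4 to reach tetravalent palladium, from which reductive elimination forms C4–C4a (the ortho-alkylation of the Catellani reaction). Because C8a is now flanked by the C8 methyl group and the new chain, norbornene is expelled by β-carbon elimination, and the arylpalladium so formed binds the tethered tertiary hydroxyl, which Cs2CO3 deprotonates to the seven-membered chelate 7. C–O reductive elimination from 7 forms O1–C8a and closes the dihydropyran ring, a six-membered ring made by contraction of the seven-membered palladacycle (formally a 6-exo attack of O1 on the ipso carbon), and frees zerovalent palladium. The closest known reaction types are the palladium/norbornene annulation of aryl iodides with epoxides to 2,3-dihydrobenzofurans, the Catellani ortho-alkylation with primary alkyl bromides, and the palladium-catalysed intramolecular etherification of aryl halides with tertiary alcohols to chromans; what is new is their union with a γ-bromo tertiary alcohol to close the six-membered ring. No stereocentre is created: C2 comes from 4 with retention because none of its four bonds is made or broken, and since C2 bears no hydrogen the palladium alkoxide cannot undergo β-hydride elimination. The step needs one alkylation at C4a followed by ipso C–O coupling in place of a second alkylation, ipso reduction or Heck termination, and this is secured by the C8 methyl group (a single free ortho C–H), by the intramolecular alkoxide and by the low Heck reactivity of the trisubstituted alkenes.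

**Step 6**
Reactants: 8 (R)-δ-tocotrienol methoxymethyl ether
Product: 9 (R)-δ-tocotrienol
Conditions: HCl (cat.), MeOH–THF, rt to 40 °C
Reagents that add atoms: none
Why: Acid-catalysed acetal exchange with methanol should remove the phenolic MOM group as dimethoxymethane under conditions mild enough for the trisubstituted alkenes and the chroman ether.

**Step 7**
Reactants: 9 (R)-δ-tocotrienol
Product: 11 (2R)-5-formyl-δ-tocotrienol, via 5-hydroxymethyl-δ-tocotrienol 10 (not isolated)
Conditions: MgCl2, Et3N, (CH2O)n, THF, reflux
Reagents that add atoms: paraformaldehyde (as formaldehyde), C=O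
Why: In this magnesium-phenoxide-directed ortho-formylation (Casnati–Skattebøl reaction), ortho-hydroxymethylation to 10 and hydride transfer to a second formaldehyde give the salicylaldehyde, and attack at C5 instead of C7 is expected because the fused dihydropyran ring makes C5 the more nucleophilic ortho position of δ-chromanols and its tied-back C4 methylene is smaller than the C8 methyl group beside C7.

**Compound list**
1 | (2E,6E,10E)-3,7,11,15-tetramethylhexadeca-2,6,10,14-tetraen-1-ol (all-E geranylgeraniol) | CC(C)=CCC/C(C)=C/CC/C(C)=C/CC/C(C)=C/CO | starting material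
2 | [(2R,3R)-3-methyl-3-[(3E,7E)-4,8,12-trimethyltrideca-3,7,11-trien-1-yl]oxiran-2-yl]methanol | CC(C)=CCC/C(C)=C/CC/C(C)=C/CC[C@@]1(C)O[C@@H]1CO | intermediate
3 | (3R,6E,10E)-3,7,11,15-tetramethylhexadeca-6,10,14-triene-1,3-diol | CC(C)=CCC/C(C)=C/CC/C(C)=C/CC[C@](O)(C)CCO | intermediate
4 | (3R,6E,10E)-1-bromo-3,7,11,15-tetramethylhexadeca-6,10,14-trien-3-ol | CC(C)=CCC/C(C)=C/CC/C(C)=C/CC[C@](O)(C)CCBr | intermediate
5 | 4-iodo-3-methylphenol | Cc1cc(O)ccc1I | starting material
6 | 1-iodo-4-(methoxymethoxy)-2-methylbenzene | COCOc1ccc(I)c(C)c1 | intermediate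
7 | seven-membered aryl(alkoxo) chelate of divalent palladium, C8a–Pd–O1 (XPhos on palladium not drawn) | CC(C)=CCC/C(C)=C/CC/C(C)=C/CC[C@]1(C)CCc2cc(OCOC)cc(C)c2[Pd]O1 | intermediate
8 | (2R)-6-(methoxymethoxy)-2,8-dimethyl-2-[(3E,7E)-4,8,12-trimethyltrideca-3,7,11-trien-1-yl]chromane | CC(C)=CCC/C(C)=C/CC/C(C)=C/CC[C@]1(C)CCc2cc(OCOC)cc(C)c2O1 | intermediate
9 | (2R)-2,8-dimethyl-2-[(3E,7E)-4,8,12-trimethyltrideca-3,7,11-trien-1-yl]chroman-6-ol ((R)-δ-tocotrienol) | CC(C)=CCC/C(C)=C/CC/C(C)=C/CC[C@]1(C)CCc2cc(O)cc(C)c2O1 | intermediate
10 | (2R)-5-(hydroxymethyl)-2,8-dimethyl-2-[(3E,7E)-4,8,12-trimethyltrideca-3,7,11-trien-1-yl]chroman-6-ol (present as its magnesium phenoxide) | CC(C)=CCC/C(C)=C/CC/C(C)=C/CC[C@]1(C)CCc2c(CO)c(O)cc(C)c2O1 | intermediate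
11 | (2R)-6-hydroxy-2,8-dimethyl-2-[(3E,7E)-4,8,12-trimethyltrideca-3,7,11-trien-1-yl]chromane-5-carbaldehyde | CC(C)=CCC/C(C)=C/CC/C(C)=C/CC[C@]1(C)CCc2c(C=O)c(O)cc(C)c2O1 | target

**Step count**
Total steps: 7. Longest linear sequence: 6 steps (steps 1, 2, 3, 5, 6, 7, from 1 to 11).

**Steps most likely to fail**

Step 5 (proposed new method).
- What may go wrong: ipso C–O reductive elimination from the electron-rich, doubly ortho-substituted arylpalladium alkoxide may be slower than ipso reduction. The hot carbonate may also consume the γ-bromo alcohol by ring closure to the oxetane or by fragmentation before it reaches the palladacycle.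
- Fallback (known chemistry only, sets out from 4, rejoins at 9): the two bonds are made one after the other on a 1,2-dihaloarene.
 - Purchased 4-methoxy-2-methylaniline F1 is iodinated ortho to nitrogen (ICl, CaCO3, CH2Cl2–MeOH) to 2-iodo-4-methoxy-6-methylaniline F2.
 - Sandmeyer bromination (NaNO2, HBr, then CuBr) gives 2-bromo-1-iodo-5-methoxy-3-methylbenzene F3.
 - Bromo alcohol 4 is silylated (Et3SiOTf, 2,6-lutidine, CH2Cl2, −78 °C) to the triethylsilyl ether of 4 F4.
 - LiCl-promoted zinc insertion (zinc dust, THF, 50 °C) converts F4 to the alkylzinc bromide F5.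
 - Negishi coupling (Pd(OAc)2, SPhos, THF, rt) at the C–I bond of F3 forms C4–C4a and gives the aryl bromide silyl ether F6.
 - Bu4NF in THF frees the tertiary alcohol, giving the aryl bromide alcohol F7.
 - Palladium-catalysed intramolecular etherification (Pd(OAc)2, 2-(di-tert-butylphosphino)-1,1'-binaphthyl, Cs2CO3, toluene, 80 °C) forms O1–C8a without touching C2 and gives (R)-δ-tocotrienol methyl ether F8.
 - NaSEt in DMF at 120 °C cleaves the methyl ether to 9.

Step 7.
- What may go wrong: poor regioselectivity between the two free ortho positions C5 and C7, and over-formylation.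
- Fallback (sets out from 4, rejoins at 11): the formyl carbon is bought with the ring, so the regiochemistry is fixed by construction.
 - Purchased 2-hydroxy-4-methylbenzaldehyde F9 is iodinated para to the hydroxyl (NIS, cat. CF3CO2H, MeCN) to 2-hydroxy-5-iodo-4-methylbenzaldehyde F10.
 - Protection (MOMCl, iPr2NEt) gives 5-iodo-2-(methoxymethoxy)-4-methylbenzaldehyde F11.
 - Annulation with 4 under the conditions of step 5 gives the methoxymethyl ether of the target F12.
 - Removal of the acetal as in step 6 gives 11.
 - This is held in reserve because the C4a–H to be palladated then lies next to the formyl group.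

Step 3.
- What may go wrong: loss of chemoselectivity during phosphonium activation, through ionisation or dehydration of the tertiary alcohol or cyclic ether formation from the 1,3-diol.
- Fallback (sets out from 3, rejoins at 4): an isolable sulfonate replaces the phosphonium intermediate.
 - Selective sulfonylation of the primary hydroxyl (TsCl, Et3N, cat. DMAP, CH2Cl2, 0 °C) gives the primary monotosylate of 3 F13.
 - Finkelstein-type displacement with LiBr in acetone at 40 °C gives 4.

**Further compounds**
F1 | step 5 | 4-methoxy-2-methylaniline (purchased for the fallback) | COc1ccc(N)c(C)c1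
F2 | step 5 | 2-iodo-4-methoxy-6-methylaniline | COc1cc(C)c(N)c(I)c1
F3 | step 5 | 2-bromo-1-iodo-5-methoxy-3-methylbenzene | COc1cc(C)c(Br)c(I)c1
F4 | step 5 | triethylsilyl ether of 4, {[(3R,6E,10E)-1-bromo-3,7,11,15-tetramethylhexadeca-6,10,14-trien-3-yl]oxy}triethylsilane | CC(C)=CCC/C(C)=C/CC/C(C)=C/CC[C@](O[Si](CC)(CC)CC)(C)CCBr
F5 | step 5 | alkylzinc bromide, [(3R,6E,10E)-3,7,11,15-tetramethyl-3-(triethylsilyloxy)hexadeca-6,10,14-trien-1-yl]zinc bromide | CC(C)=CCC/C(C)=C/CC/C(C)=C/CC[C@](O[Si](CC)(CC)CC)(C)CC[Zn]Br
F6 | step 5 | aryl bromide silyl ether, {[(3R,6E,10E)-1-(2-bromo-5-methoxy-3-methylphenyl)-3,7,11,15-tetramethylhexadeca-6,10,14-trien-3-yl]oxy}triethylsilane | CC(C)=CCC/C(C)=C/CC/C(C)=C/CC[C@](O[Si](CC)(CC)CC)(C)CCc1cc(OC)cc(C)c1Br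
F7 | step 5 | aryl bromide alcohol, (3R,6E,10E)-1-(2-bromo-5-methoxy-3-methylphenyl)-3,7,11,15-tetramethylhexadeca-6,10,14-trien-3-ol | CC(C)=CCC/C(C)=C/CC/C(C)=C/CC[C@](O)(C)CCc1cc(OC)cc(C)c1Br
F8 | step 5 | (R)-δ-tocotrienol methyl ether, (2R)-6-methoxy-2,8-dimethyl-2-[(3E,7E)-4,8,12-trimethyltrideca-3,7,11-trien-1-yl]chromane | CC(C)=CCC/C(C)=C/CC/C(C)=C/CC[C@]1(C)CCc2cc(OC)cc(C)c2O1
F9 | step 7 | 2-hydroxy-4-methylbenzaldehyde (purchased for the fallback) | Cc1ccc(C=O)c(O)c1
F10 | step 7 | 2-hydroxy-5-iodo-4-methylbenzaldehyde | Cc1cc(O)c(C=O)cc1I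
F11 | step 7 | 5-iodo-2-(methoxymethoxy)-4-methylbenzaldehyde | Cc1cc(OCOC)c(C=O)cc1I
F12 | step 7 | methoxymethyl ether of the target, (2R)-6-(methoxymethoxy)-2,8-dimethyl-2-[(3E,7E)-4,8,12-trimethyltrideca-3,7,11-trien-1-yl]chromane-5-carbaldehyde | CC(C)=CCC/C(C)=C/CC/C(C)=C/CC[C@]1(C)CCc2c(C=O)c(OCOC)cc(C)c2O1
F13 | step 3 | primary monotosylate of 3, (3R,6E,10E)-3-hydroxy-3,7,11,15-tetramethylhexadeca-6,10,14-trien-1-yl 4-methylbenzenesulfonate | CC(C)=CCC/C(C)=C/CC/C(C)=C/CC[C@](O)(C)CCOS(=O)(=O)c1ccc(C)cc1
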